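You read the flasks at 12 min, and this is what you take over.

| flask | starting material | coupling partner | temperature | remark | time |
|---|---|---|---|---|---|
| south-east | 0.30 M | 1.5 equiv | 20 °C | run made earlier |  |
| west | 0.30 M | 0.75 equiv | 31 °C | run made earlier |  |
| north-west | 0.30 M | 3 equiv | 20 °C | run made earlier |  |
| red | 0.30 M | 1.50 equiv (fed, over 2.5 min) | 25 °C | all else is in the flask from the start; the feed brings no volume worth counting | 12 min |
| ochre | 0.30 M (fed, over 2.5 min) | 1.50 equiv |  | the addition at −5 °C, then warmed to 25 °C; the feed brings no volume worth counting | 12 min |
| violet | 0.30 M (in portions, 3, over 2.5 min) | 1.50 equiv | 25 °C | first portion at the start, last at 2.5 min | 12 min |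
| grey | 0.30 M (fed, over 2.5 min) | 1.50 equiv | 25 °C | all else is in the flask from the start; the feed brings no volume worth counting | 12 min |

- south-east (time / min: target / %, starting material / %): 0.833: 21, 70; 2.50: 38, 45; 5.00: 48, 40; 8.00: 51, 35
- west (time / min: target / %, starting material / %): 2.50: 28, 70; 5.00: 29, 69; 8.00: 26, 68; 10.0: 29, 70
- north-west (time / min: target / %, starting material / %): 0.833: 34, 39; 2.00: 45, 20; 4.00: 53, 9; 10.0: 56, 3

(scatter of a reading: 1.5 percentage points)

- the numbers in the tables scatter with a standard deviation of 1.5 percentage points

- which flask leads in amount of target, in percent of the starting material charged ("all alike" within 1.5 percentage points) (red / ochre / violet / grey / all alike)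
- how much target is there at the end, in percent of the starting material charged: red
- how much target is there at the end, in percent of the starting material charged: ochre
- how much target is there at the end, in percent of the starting material charged: violet
- how much target is there at the end, in percent of the starting material charged: grey

The west run stands still near 70% starting material, so I read coupling partner, the limiting reagent there, as lost by a route of its own. I take coupling and decay as both first order in it, so dividing one rate by the other removes time and integrates in closed form: once coupling partner is used up, its charge equals what was coupled plus K times the logarithm of charged over remaining starting material. On that assumption this holds at one temperature however the coupling partner goes in, provided the starting material was there from the start. I count starting material that shows neither as itself nor as target as having taken two coupling partner. The last west readings give 0.370 M, and the last south-east readings, treating that run as nearly stopped, give 0.203 M. At 25 °C I take K as 0.267 M, the waste concentration: the [starting material] at which coupling partner splits evenly between coupling and decay.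

Red starts at 0.30 M, above K. If 40.0% remains, with south-east's share of missing material, the balance needs 0.463 M against 0.450 M charged, so I expect roughly 40.0% starting material left in red. In grey, [starting material] averages at most 0.150 M during the feed, below K, so I expect grey well behind red. Leave the bath alone: I read K larger at 31 °C than at 20 °C.

The forecast puts red first, with 52% in red, 48% in ochre, 35% in violet and 32% in grey, holding that “Feeding starting material lets partner decay before use”.

The flasks give 54.9% in red, 49.5% in ochre, 38.6% in violet and 38.3% in grey, and red keeps 36% starting material.

    starting material + coupling partner → target (k = 0.0217 M⁻¹ s⁻¹, Ea = 49.0 kJ mol⁻¹)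
    starting material + 2 coupling partner → side product (k = 0.0270 M⁻² s⁻¹, Ea = 43.0 kJ mol⁻¹)
    coupling partner → decomposed reagent (k = 0.00553 s⁻¹, Ea = 93.0 kJ mol⁻¹)
    2 coupling partner → self-condensation product (k = 5.33 × 10⁻⁴ M⁻¹ s⁻¹, Ea = 79.0 kJ mol⁻¹)
    (constants at 25 °C)

Decay of coupling partner is the largest single effect in the gap of 17 points between red and grey: without that step the gap is 6.2 points. In red, K times the logarithm gives 0.273 M against 0.225 M decomposed reagent at 12.0 min. A repeat of red at 0.51 M starting material, equivalents held, gives 0.376 M by the same reckoning against 0.296 M simulated, and that flask holds 61.5% target.

The numbers in the tables come from a simulation from invented constants.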